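## Retrosynthetic overview
1. Ampelopsin B (**14**) comes from global demethylation of its pentamethyl ether **13**. **13** comes from an acid-mediated cationic Friedel–Crafts closure of stilbene **12**, which forms the seven-membered ring last and sets the C-10 aryl stereocentre.
2. **12** comes from a Suzuki coupling on aryl bromide **10**. The trans-2,3-diaryl-dihydrobenzofuran **10** (five-membered ring) comes from SN1 cyclodehydration of diarylethanol **9**, which sets C-2.
3. **9** comes from ozonolysis and reduction of Claisen product **8**. The C-3 benzhydryl stereocentre of **8** is made by an aromatic Claisen [3,3] rearrangement of aryl ether **7**, with chirality transferred from the carbinol carbon.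
4. **7** comes from Mitsunobu etherification of (S)-allylic alcohol **5**, which comes from hydroarylation of alkynol **3**, which comes from Sonogashira coupling of (S)-but-3-yn-2-ol (**1**).

**Assumptions**
- (S)-But-3-yn-2-ol and the aryl building blocks are commercial.
- The Claisen goes through a chair transition state with the C-2 methyl pseudo-equatorial, so the (R)-ether gives (R)-C3.
- Acid cyclisation of **12** gives the natural C-10 diastereomer, as in the known ε-viniferin to ampelopsin B cyclisation.

## Route

**Step 1**
Reactants: **1** (S)-but-3-yn-2-ol; **2** 1-iodo-3,5-dimethoxybenzene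
Product: **3** (S)-4-(3,5-dimethoxyphenyl)but-3-yn-2-ol
Conditions: Pd(PPh3)2Cl2 (2 mol %), CuI (4 mol %), Et3N, THF, rt
Reagents that add atoms: none
Why: Sonogashira coupling of a terminal alkyne under mild, non-epimerising conditions; the only stereocentre (the carbinol, from the chiral alcohol) is untouched.

**Step 2**
Reactants: **3**; **4** 4-methoxyphenylboronic acid
Product: **5** (2S,3Z)-4-(3,5-dimethoxyphenyl)-3-(4-methoxyphenyl)but-3-en-2-ol
Conditions: [Rh(OH)(cod)]2 (3 mol %), dioxane/H2O (10:1), 60 °C
Reagents that add atoms: none
Why: Rh-catalysed syn-hydroarylation (Hayashi–Miyaura type). The O–Rh five-membered chelate and the aryl-stabilised Rh–C place the new aryl next to the carbinol, and syn addition fixes the Z geometry; the carbinol carbon is not affected.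

**Step 3**
Reactants: **5**; **6** 3-bromo-5-methoxyphenol
Product: **7** 1-bromo-3-methoxy-5-{[(2R,3Z)-4-(3,5-dimethoxyphenyl)-3-(4-methoxyphenyl)but-3-en-2-yl]oxy}benzene
Conditions: PPh3, DIAD, THF, 0 °C to rt
Reagents that add atoms: none
Why: Mitsunobu etherification of the acidic phenol with a secondary alcohol proceeds with clean SN2 inversion, so the (S)-alcohol gives the (R)-ether.

**Step 4**
Reactants: **7**
Product: **8** 3-bromo-2-[(1R)-1-(3,5-dimethoxyphenyl)-2-(4-methoxyphenyl)but-2-en-1-yl]-5-methoxyphenol (Me trans to the benzhydryl carbon)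
Conditions: PhNEt2, 200 °C, sealed tube or microwave, 2 h
Reagents that add atoms: none
Why: Aromatic Claisen [3,3]-sigmatropic rearrangement. The C–C bond forms on the same face as the breaking C–O bond, so the carbinol stereocentre sets the new benzhydryl centre (C-3 of the target) by chirality transfer. The ortho carbon flanked by Br is favoured by both the meta-OMe and the meta-Br.

**Step 5**
Reactants: **8**
Product: **9** 3-bromo-2-[(1S)-1-(3,5-dimethoxyphenyl)-2-hydroxy-2-(4-methoxyphenyl)ethyl]-5-methoxyphenol (C-2 carbinol epimers, not separated)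
Conditions: O3, CH2Cl2/MeOH (4:1), −78 °C; then NaBH4, −78 to 0 °C (one pot)
Reagents that add atoms: ozone, [O-][O+]=O (its oxygen ends up as the carbinol OH); NaBH4 delivers only H
Why: Ozonolysis of the conjugated trisubstituted alkene gives the diaryl ketone, which is reduced in the same pot before the epimerisable α,α-diaryl ketone can racemise. The acetaldehyde fragment is lost, and the carbinol configuration is irrelevant because step 6 goes through a cation.

**Step 6**
Reactants: **9**
Product: **10** (2S,3S)-4-bromo-3-(3,5-dimethoxyphenyl)-6-methoxy-2-(4-methoxyphenyl)-2,3-dihydro-1-benzofuran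
Conditions: p-TsOH·H2O (10 mol %), toluene, 50 °C
Reagents that add atoms: none
Why: Acid-catalysed intramolecular SN1 etherification (dehydrative 5-exo closure). Both carbinol epimers ionise to the same p-methoxybenzylic cation, and the phenol closes to the thermodynamically preferred 2,3-trans isomer, setting C-2. C-3 is not ionisable and is retained.

**Step 7**
Reactants: **10**; **11** (E)-2-(4-methoxystyryl)-4,4,5,5-tetramethyl-1,3,2-dioxaborolane
Product: **12** (2S,3S)-3-(3,5-dimethoxyphenyl)-6-methoxy-2-(4-methoxyphenyl)-4-[(E)-4-methoxystyryl]-2,3-dihydrobenzofuran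
Conditions: Pd(OAc)2 (5 mol %), SPhos (10 mol %), K3PO4, toluene/H2O (10:1), 90 °C
Reagents that add atoms: none
Why: Suzuki–Miyaura coupling with a bulky biaryl phosphine copes with the hindered C-4 bromide and retains E-alkene geometry. The mild base leaves the benzylic stereocentres intact.

**Step 8**
Reactants: **12**
Product: **13** pentamethyl ampelopsin B
Conditions: TfOH (10 mol %), CH2Cl2, −20 to 0 °C
Reagents that add atoms: none
Why: Protonation of the anisyl-stabilised styrene gives a benzylic cation that is attacked by the activated ortho carbon of the 3,5-dimethoxyphenyl ring (intramolecular Friedel–Crafts alkylation). The rigid trans-fused bicycle allows only one facial approach, which sets the C-10 stereocentre.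

**Step 9**
Reactants: **13**
Product: **14** ampelopsin B
Conditions: BBr3 (10 equiv), CH2Cl2, −78 °C to rt; H2O quench
Reagents that add atoms: none (the aqueous quench supplies only H)
Why: BBr3 cleaves all five aryl methyl ethers. The low temperature spares the benzylic ether and the three stereocentres.

## Compound list
1 | (S)-but-3-yn-2-ol | C[C@H](O)C#C | starting material
2 | 1-iodo-3,5-dimethoxybenzene | COc1cc(I)cc(OC)c1 | starting material
3 | (S)-4-(3,5-dimethoxyphenyl)but-3-yn-2-ol | C[C@H](O)C#Cc1cc(OC)cc(OC)c1 | intermediate
4 | 4-methoxyphenylboronic acid | COc1ccc(B(O)O)cc1 | starting material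
5 | (2S,3Z)-allylic alcohol | C[C@H](O)/C(c1ccc(OC)cc1)=C\c1cc(OC)cc(OC)c1 | intermediate
6 | 3-bromo-5-methoxyphenol | COc1cc(O)cc(Br)c1 | starting material
7 | (2R,3Z)-aryl allyl ether | C[C@@H](Oc1cc(Br)cc(OC)c1)/C(c1ccc(OC)cc1)=C\c1cc(OC)cc(OC)c1 | intermediate
8 | Claisen product (phenol) | C/C=C(/[C@@H](c1cc(OC)cc(OC)c1)c1c(Br)cc(OC)cc1O)c1ccc(OC)cc1 | intermediate
9 | 1,2-diaryl-2-hydroxyethyl phenol (C-2 epimer mixture) | COc1ccc(cc1)C(O)[C@@H](c1cc(OC)cc(OC)c1)c1c(Br)cc(OC)cc1O | intermediate
10 | (2S,3S)-4-bromo-dihydrobenzofuran | COc1ccc(cc1)[C@H]1Oc2cc(OC)cc(Br)c2[C@@H]1c1cc(OC)cc(OC)c1 | intermediate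
11 | (E)-4-methoxystyryl-Bpin | COc1ccc(/C=C/B2OC(C)(C)C(C)(C)O2)cc1 | starting material
12 | permethyl ε-viniferin-type stilbene | COc1ccc(cc1)[C@H]1Oc2cc(OC)cc(/C=C/c3ccc(OC)cc3)c2[C@@H]1c1cc(OC)cc(OC)c1 | intermediate
13 | pentamethyl ampelopsin B | COc1ccc([C@@H]2Cc3cc(OC)cc4c3[C@H](c3cc(OC)cc(OC)c32)[C@@H](c2ccc(OC)cc2)O4)cc1 | intermediate
14 | ampelopsin B | Oc1ccc([C@@H]2Cc3cc(O)cc4c3[C@H](c3cc(O)cc(O)c32)[C@@H](c2ccc(O)cc2)O4)cc1 | target

## Totals
Total steps: 9. Longest linear sequence: 9 steps (1 → 3 → 5 → 7 → 8 → 9 → 10 → 12 → 13 → 14).

## Three steps most likely to fail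
1. **Step 4 (Claisen).** The congested ortho position may give the wrong regioisomer, and the high temperature may erode ee through ion-pair racemisation.
   - Fallback: use the aryl ether of 3-hydroxy-5-methoxybenzaldehyde (a smaller CHO in place of Br), which should improve regioselectivity at lower temperature. Install the stilbene later by Horner–Wadsworth–Emmons olefination.
2. **Step 2 (hydroarylation).** Regio- or stereoselectivity may be poor, giving a mixture of E/Z isomers or aryl on the wrong alkyne carbon.
   - Fallback: start from (S)-lactate, make the O-TBS Weinreb amide, add 4-MeOC6H4MgBr to give the aryl ketone, then use a Horner–Wittig olefination with the 3,5-dimethoxybenzyl phosphine oxide. Separate the Z isomer and desilylate.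
3. **Step 8 (Friedel–Crafts closure).** The acid may ionise the benzylic C-2 ether and scramble C-2, or give the wrong C-10 diastereomer.
   - Fallback: skip isolating **13**. Treat stilbene **12** with excess BBr3 so that in-situ HBr drives cyclisation together with demethylation in one pot at low temperature.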